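## The problem

Target 23 is an unsymmetrical 2,5-dimethoxy-3,6-bis(indol-3-yl)-1,4-benzoquinone. In the numbering used here, C1 and C4 are the carbonyl carbons, C2 and C5 carry the methoxy groups, C3 carries the 2-(2-methylbut-3-en-2-yl)indol-3-yl group and C6 the unsubstituted indol-3-yl group. The central ring is fully substituted, and each indole-bearing carbon must sit between one carbonyl carbon and one methoxy carbon. The 2,5- (not 2,6-) arrangement of the methoxy groups and the para placement of two different indoles therefore have to follow from the construction, not from separating isomers. The molecule has no stereocenter, so nothing has to be set or relayed; the only stereochemical elements of the route are a transient alkene geometry and a racemic carbinol carbon, and both are erased. The C3–indole bond joins a ring carbon to an indole C3 that lies next to a quaternary carbon, so any bond formation at that position is sterically hard. Three groups limit the reagents that can be used late in the route: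
- the 1,1-dimethylallyl group, which rules out strong acid and hydrogenation;
- the two methoxy-bearing quinone carbons, which are vinylogous esters open to hydroxide and amines;
- the electron-rich indoles, which rule out strong oxidants.

The feature that opens the problem is that C4(=O)–C3(indolyl)–C2(OMe)–C1(=O) is a 3-methoxy-4-arylcyclobutenedione in disguise, and C6(indolyl)=C5(OMe) is a 1-aryl-2-methoxyvinyl unit. Joining C1 to C6 by carbonyl addition and C4 to C5 by electrocyclization gives the ring with all six substituents in order and at the hydroquinone oxidation level.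

## Retrosynthesis

**23 to 21 to 20.** The N–Si bond of the plain indole and the N–CO2t-Bu bond of the prenylated indole are cut, and the two C=O groups are taken back to phenolic C–OH. A silyl group and a carbamate are preferred to an alkoxymethyl-type group on nitrogen, because they come off with fluoride at 0 °C and with methoxide in methanol. Methoxide attack at C2 or C5 of the quinone only exchanges methoxy for methoxy. Hydroquinone 20 is the direct product of the ring-forming step and needs only a mild two-electron oxidation to quinone 21.

**20 to 17 (key disconnection).** The C4–C5 bond is cut, which takes the benzene ring back to a four-membered ring carrying a vinyl group: the 4-alkenyl-4-hydroxycyclobutenone 17. Cutting one of the biaryl bonds (C3–indole or C6–indole) instead would require a cross-coupling on a hexasubstituted arene at a hindered indole C3. It would also leave the ring as a tetramethoxybenzene that must later be oxidatively demethylated beside two indoles. Cutting C4–C5 delivers the ring substituents already in sequence and at the right oxidation level. Compound 17 is an isomer of 20, but it falls apart in one further cut into two pieces of similar size. The forward reaction must open the four-membered ring with the vinyl group turned towards the ketene (dienylketene 18), close the six-membered ring (dienone 19) and enolize.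

**17 to 9 and 16 (from 15).** The C1–C6 bond between the carbinol carbon and the vinyl carbon is cut, giving cyclobutenedione 9 and vinyllithium 16, which is generated from stannane 15. The prenylated indole is placed on the dione and the plain indole on the vinyl unit, not the reverse, for two reasons. The tert-alkyl group twists the indole out of conjugation with the dione and shields the carbonyl next to it, and the N-Boc group lowers donation from the indole nitrogen. The carbonyl next to C–OMe is therefore the clearly more electrophilic one, the other being a vinylogous ester carbonyl. The reverse pairing would put a coplanar, electron-rich indole in conjugation with the carbonyl that has to be attacked and would require a very hindered vinyl nucleophile. The forward reaction must give 1,2-addition at that carbonyl, and the vinyllithium must not lose lithium methoxide.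

**15 to 14 to 13 to 12 to 10 and 11.** The C–Sn bond is traced to the C–O bond of enol triflate 14, and this to the enolate of ketone 13. The N–Si bond of 13 is cut to give 12, and the acyl–C3 bond of 12 is cut to give indole 10 and methoxyacetyl chloride 11. This path is one step longer than a Shapiro reaction on 13, but it fixes the geometry. The chelated (Z)-enolate places the triflate, then tin, then lithium cis to the methoxy group. A β-methoxyvinyllithium with lithium trans to the methoxy group, the likely Shapiro outcome, is set up for antiperiplanar loss of methoxide to an alkyne. Each step must retain the alkene geometry.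

**9 to 8 to 4 and 6; 6 to 5; 4 to 1 and 2.** The N–Boc bond is cut to give 8. The bond from indole C3 to the four-membered ring is cut to give 2-(2-methylbut-3-en-2-yl)indole 4 and squaric acid dichloride 6, which comes from squaric acid 5. The substitution on 6 needs no metal and no halogenated indole, and C2 of 4 is blocked, so only C3 can react. The remaining C–Cl bond is exchanged for C–OMe in the same flask through chloride 7. Indole 4 is cut at N1–C2 and C2–C3 to give 2-methylaniline 1 and the non-enolizable ester 2, joined through the N-silyl aniline 3. This builds the quaternary carbon into the indole from a bought ester instead of installing a reverse prenyl group on a formed indole.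

## Roads not taken

**Alternative 1:** The cut is through N1–C2 and the C3–aryl bond of the prenylated indole. In the forward step, zerovalent palladium inserts into aryl iodide A1. The arylpalladium iodide activates the alkyne of trifluoroacetanilide A2 for anti aminopalladation, and reductive elimination gives the 2,3-disubstituted indole A3.
- Merits: the pyrrole ring and the most hindered biaryl bond form in one step. The central ring arrives as a symmetric tetramethoxybenzene, so the order of methoxy and carbonyl carbons cannot go wrong: either para pair of methoxy carbons gives the same quinone.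
- Weak points: the reductive elimination must join a di-ortho-methoxy aryl group to a carbon flanked by a quaternary centre, and simple cyclization to the 3-unsubstituted indole competes. The end game needs oxidative demethylation with a reagent such as (NH4)2Ce(NO3)6 beside two indoles and a terminal alkene, with ortho-quinone formation as a side path. The tosyl group must then be removed from a base-sensitive quinone.
- Comparison: this road is at least as convergent and avoids the question of which dione carbonyl an organolithium attacks. The chosen plan sets against it that the ring is born as hydroquinone 20, one Ag2O oxidation from the quinone, so no strong oxidant meets the indoles.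

**Alternative 2:** The cut is through the C2–C(quaternary) bond and the C3–aryl bond of the prenylated indole. In the forward step, the 2-lithio derivative of N-Boc-indole A4 and tertiary allyl boronic ester A5 form a boronate. The arylpalladium iodide from A1 attacks C3 while the 1,1-dimethylallyl group shifts from boron to C2, and oxidative work-up removes boron and restores the indole as A6.
- Merits: three simple components, and both indole substituents are set in one operation starting from indole itself. On paper this is the shortest route to the hindered half.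
- Weak points: the boronate must form at a tertiary boronic ester. The migrating group is a tertiary allyl group that can shift with allylic transposition to the linear prenyl isomer. The electrophile is a hindered aryl palladium species, not the π-allyl species for which this shift is best known. The product carries the same tetramethoxybenzene and needs the same oxidative demethylation and two deprotections.
- Comparison: where it works it is shorter than the chosen route. The chosen plan offers instead that every bond is made by a reaction type with close precedent on its substrate class, and that the oxidation level is reached without a strong oxidant.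

**Alternative 3:** The cut is through two ring bonds, so that the central ring comes from cyclobutenone A7 and the indolyl methoxyalkyne A8. On heating, A7 opens to a vinylketene and adds A8 in a [2+2] sense. The new cyclobutenone then opens and closes by 6π electrocyclization to the pentasubstituted phenol A9.
- Merits: the ring forms from two fragments in one step with the substituent order fixed by ketene polarity. A9 is an air-stable p-methoxyphenol that a mild oxidant turns into the quinone. No β-methoxyvinyllithium is needed, and in these respects this road is better than the chosen one.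
- Weak points: both partners are costly. A8 is a methyl ynol ether on an indole C3 beside a quaternary carbon, hard to make and to keep. A7 is a 4-methoxycyclobutenone that itself has to be derived from a squarate by reduction. The intermolecular [2+2] step must bring the ketene carbon to the alkyne carbon that carries the bulky indole, so it competes with ketene dimerization.
- Comparison: the chosen plan sets against this a ring closure that is intramolecular, so it needs no excess of a precious partner, and two building blocks (9 and 15) that each come in four steps from bought materials.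

Key step: step 10

## Route

Remark on the chemistry: the carbinol carbon of 17 and the sp3 ring carbon of 19 are formed racemic and are both erased on the way to 20, so no stereocontrol is needed. The (Z) geometry of the vinyl unit is carried with retention from 14 to 17.

Step 1
Reactants: 1 2-methylaniline; 2 methyl 2,2-dimethylbut-3-enoate
Product: 4 2-(2-methylbut-3-en-2-yl)-1H-indole, via N-(trimethylsilyl)-2-methylaniline 3 (not isolated)
Conditions: n-BuLi (1 equiv), Me3SiCl, Et2O, 0 °C; sec-BuLi (2.2 equiv), hexane/Et2O, 0 °C; then 2, THF, −78 °C to rt; aq. NH4Cl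
Reagents that add atoms: none
Why: Madelung-type indole synthesis in its N-silyl dianion form: the N,C-dilithio species of 3 is acylated at the benzylic carbon by the non-enolizable ester 2, and the N-silyl anilide closes onto the ketone with loss of silanolate (aza-Peterson-type) to give the 2-substituted indole without any acid.

Step 2
Reactants: 5 squaric acid (3,4-dihydroxycyclobut-3-ene-1,2-dione)
Product: 6 3,4-dichlorocyclobut-3-ene-1,2-dione
Conditions: (COCl)2, DMF (cat.), CH2Cl2, rt to reflux
Reagents that add atoms: oxalyl chloride (O=C(Cl)C(=O)Cl)
Why: Vilsmeier-type chlorination of a vinylogous carboxylic acid, the standard preparation of squaric acid dichloride.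

Step 3
Reactants: 4 2-(2-methylbut-3-en-2-yl)-1H-indole; 6 3,4-dichlorocyclobut-3-ene-1,2-dione
Product: 8 3-methoxy-4-[2-(2-methylbut-3-en-2-yl)-1H-indol-3-yl]cyclobut-3-ene-1,2-dione, via 3-chloro-4-indolylcyclobutenedione 7 (not isolated)
Conditions: 6 (1.3 equiv), CH2Cl2, 0 °C to rt; then MeOH, rt
Reagents that add atoms: methanol (CO)
Why: Friedel–Crafts-type addition–elimination of indole C3 (C2 is blocked) on the vinylogous acid chloride, then methanolysis of the remaining vinylogous acid chloride; the excess of 6 suppresses double arylation.

Step 4
Reactants: 8 3-methoxy-4-[2-(2-methylbut-3-en-2-yl)-1H-indol-3-yl]cyclobut-3-ene-1,2-dione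
Product: 9 tert-butyl 3-(2-methoxy-3,4-dioxocyclobut-1-en-1-yl)-2-(2-methylbut-3-en-2-yl)-1H-indole-1-carboxylate
Conditions: Boc2O, Et3N, DMAP (cat.), MeCN, rt
Reagents that add atoms: di-tert-butyl dicarbonate (CC(C)(C)OC(=O)OC(=O)OC(C)(C)C)
Why: DMAP-catalysed N-acylation of an acidic, acyl-conjugated indole N–H; the carbamate removes the acidic proton, lowers indole donation into the dione and can later be cleaved by methoxide.

Step 5
Reactants: 10 indole; 11 methoxyacetyl chloride
Product: 12 1-(1H-indol-3-yl)-2-methoxyethan-1-one
Conditions: Et2AlCl, CH2Cl2, 0 °C; then 11, 0 °C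
Reagents that add atoms: none
Why: Et2AlCl-mediated Friedel–Crafts acylation of unprotected indole, which is selective for C3 and needs no N-protection.

Step 6
Reactants: 12 1-(1H-indol-3-yl)-2-methoxyethan-1-one
Product: 13 2-methoxy-1-[1-(triisopropylsilyl)-1H-indol-3-yl]ethan-1-one
Conditions: NaH, THF, 0 °C; i-Pr3SiCl, 0 °C to rt
Reagents that add atoms: triisopropylsilyl chloride (CC(C)[Si](Cl)(C(C)C)C(C)C)
Why: N-silylation of the sodium salt; the vinylogous amide N–H is far more acidic than the α-CH2, and the triisopropylsilyl group shields C2 and withstands amide bases and alkyllithiums at low temperature.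

Step 7
Reactants: 13 2-methoxy-1-[1-(triisopropylsilyl)-1H-indol-3-yl]ethan-1-one
Product: 14 (Z)-2-methoxy-1-[1-(triisopropylsilyl)-1H-indol-3-yl]ethenyl trifluoromethanesulfonate (triflate cis to methoxy)
Conditions: KN(SiMe3)2, THF, −78 °C; PhNTf2, −78 to 0 °C
Reagents that add atoms: N-phenylbis(trifluoromethanesulfonimide) (O=S(=O)(N(c1ccccc1)S(=O)(=O)C(F)(F)F)C(F)(F)F)
Why: Kinetic enolization of an α-alkoxy aryl ketone gives the (Z)-enolate (metal bridged between enolate oxygen and methoxy, and allylic strain with the aryl group points the same way), and O-sulfonylation (enol triflate formation) fixes this geometry.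

Step 8
Reactants: 14 (Z)-2-methoxy-1-[1-(triisopropylsilyl)-1H-indol-3-yl]ethenyl trifluoromethanesulfonate
Product: 15 trimethyl{(Z)-2-methoxy-1-[1-(triisopropylsilyl)-1H-indol-3-yl]ethenyl}stannane (tin cis to methoxy)
Conditions: Me3SnSnMe3, Pd(PPh3)4 (5 mol %), LiCl, THF, 60 °C
Reagents that add atoms: hexamethylditin (C[Sn](C)(C)[Sn](C)(C)C)
Why: Stille-type stannylation of an enol triflate (oxidative addition, transmetalation with the ditin, reductive elimination) proceeds with retention of alkene geometry; LiCl assists the transmetalation.

Step 9
Reactants: 15 trimethyl{(Z)-2-methoxy-1-[1-(triisopropylsilyl)-1H-indol-3-yl]ethenyl}stannane; 9 tert-butyl 3-(2-methoxy-3,4-dioxocyclobut-1-en-1-yl)-2-(2-methylbut-3-en-2-yl)-1H-indole-1-carboxylate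
Product: 17 racemic tert-butyl 3-{3-hydroxy-2-methoxy-3-[(Z)-2-methoxy-1-(1-triisopropylsilyl-1H-indol-3-yl)ethenyl]-4-oxocyclobut-1-en-1-yl}-2-(2-methylbut-3-en-2-yl)-1H-indole-1-carboxylate, via vinyllithium 16 (not isolated)
Conditions: MeLi (0.95 equiv to 15), THF, −78 °C; then 9, −78 °C; aq. NH4Cl at −78 °C
Reagents that add atoms: none
Why: Tin–lithium exchange with retention gives 16 with lithium cis to the methoxy group (internally coordinated, with no antiperiplanar methoxide to lose). Organolithium 1,2-addition to a 3-alkoxy-4-arylcyclobutenedione then takes place at the carbonyl next to C–OMe, because the other carbonyl is a vinylogous ester and is shielded by the tert-alkyl indole. The new carbinol centre is racemic and is erased in step 10.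

Step 10
Reactants: 17 racemic tert-butyl 3-{3-hydroxy-2-methoxy-3-[(Z)-2-methoxy-1-(1-triisopropylsilyl-1H-indol-3-yl)ethenyl]-4-oxocyclobut-1-en-1-yl}-2-(2-methylbut-3-en-2-yl)-1H-indole-1-carboxylate
Product: 20 tert-butyl 3-{2,5-dihydroxy-3,6-dimethoxy-4-[1-(triisopropylsilyl)-1H-indol-3-yl]phenyl}-2-(2-methylbut-3-en-2-yl)-1H-indole-1-carboxylate, via dienylketene 18 (not isolated), via cyclohexadienone 19 (not isolated)
Conditions: toluene (degassed), 110 °C, Ar
Reagents that add atoms: none
Why: Heating opens the cyclobutenone by conrotatory 4π electrocyclic cleavage of the C(=O)–C(OH) bond to dienylketene 18. The donor hydroxyl on the breaking carbon rotates outward, so the vinyl group turns inward and ends cis to the ketene; this is the one selectivity the step needs, and the substrate itself secures it. The ketene carbon (future C4) then bonds to the methoxy-bearing vinyl carbon (future C5) in a thermally allowed disrotatory 6π electrocyclization that closes the six-membered carbocycle as dienone 19. Enolization of 19 gives the aromatic hydroquinone 20 and removes the only sp3 carbon formed, so no stereocenter has to be controlled; the racemic carbinol carbon of 17 becomes C1–OH. The closest known reaction type is the thermal ring expansion of squarate-derived 4-alkenyl-4-hydroxycyclobutenones to hydroquinones (Moore rearrangement). The methoxy group on the inside of the vinyl terminus meets only the unsubstituted sp carbon of the ketene, so ring closure should stay faster than intermolecular capture of the ketene. Neutral toluene at 110 °C should leave the 1,1-dimethylallyl group, the carbamate and the N-silyl group in place, and exclusion of air keeps 20 from partial oxidation.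

Step 11
Reactants: 20 tert-butyl 3-{2,5-dihydroxy-3,6-dimethoxy-4-[1-(triisopropylsilyl)-1H-indol-3-yl]phenyl}-2-(2-methylbut-3-en-2-yl)-1H-indole-1-carboxylate
Product: 21 tert-butyl 3-{2,5-dimethoxy-3,6-dioxo-4-[1-(triisopropylsilyl)-1H-indol-3-yl]cyclohexa-1,4-dien-1-yl}-2-(2-methylbut-3-en-2-yl)-1H-indole-1-carboxylate
Conditions: Ag2O, MgSO4, Et2O, rt
Reagents that add atoms: none
Why: Two-electron oxidation of a hydroquinone to the quinone with Ag2O, mild enough to leave the indoles, the terminal alkene and both N-protecting groups untouched.

Step 12
Reactants: 21 tert-butyl 3-{2,5-dimethoxy-3,6-dioxo-4-[1-(triisopropylsilyl)-1H-indol-3-yl]cyclohexa-1,4-dien-1-yl}-2-(2-methylbut-3-en-2-yl)-1H-indole-1-carboxylate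
Product: 23 2,5-dimethoxy-3-[2-(2-methylbut-3-en-2-yl)-1H-indol-3-yl]-6-(1H-indol-3-yl)cyclohexa-2,5-diene-1,4-dione, via mono-Boc quinone 22 (not isolated)
Conditions: Bu4NF, AcOH, THF, 0 °C; then K2CO3, MeOH, rt
Reagents that add atoms: none
Why: Buffered fluoride cleaves the N–Si bond at 0 °C, and methoxide then removes the N-Boc group by acyl transfer to methanol with indolide as leaving group; methoxide attack at the methoxy-bearing quinone carbons only exchanges like for like.

## Compound list

1 | 2-methylaniline | Cc1ccccc1N | starting material
2 | methyl 2,2-dimethylbut-3-enoate | C=CC(C)(C)C(=O)OC | starting material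
3 | N-(trimethylsilyl)-2-methylaniline | Cc1ccccc1N[Si](C)(C)C | intermediate (not isolated)
4 | 2-(2-methylbut-3-en-2-yl)-1H-indole | C=CC(C)(C)c1cc2ccccc2[nH]1 | intermediate
5 | squaric acid (3,4-dihydroxycyclobut-3-ene-1,2-dione) | OC1=C(O)C(=O)C1=O | starting material
6 | 3,4-dichlorocyclobut-3-ene-1,2-dione | ClC1=C(Cl)C(=O)C1=O | intermediate
7 | 3-chloro-4-[2-(2-methylbut-3-en-2-yl)-1H-indol-3-yl]cyclobut-3-ene-1,2-dione | C=CC(C)(C)c1[nH]c2ccccc2c1C1=C(Cl)C(=O)C1=O | intermediate (not isolated)
8 | 3-methoxy-4-[2-(2-methylbut-3-en-2-yl)-1H-indol-3-yl]cyclobut-3-ene-1,2-dione | C=CC(C)(C)c1[nH]c2ccccc2c1C1=C(OC)C(=O)C1=O | intermediate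
9 | tert-butyl 3-(2-methoxy-3,4-dioxocyclobut-1-en-1-yl)-2-(2-methylbut-3-en-2-yl)-1H-indole-1-carboxylate | C=CC(C)(C)c1n(C(=O)OC(C)(C)C)c2ccccc2c1C1=C(OC)C(=O)C1=O | intermediate
10 | indole | c1ccc2[nH]ccc2c1 | starting material
11 | methoxyacetyl chloride | COCC(=O)Cl | starting material
12 | 1-(1H-indol-3-yl)-2-methoxyethan-1-one | COCC(=O)c1c[nH]c2ccccc12 | intermediate
13 | 2-methoxy-1-[1-(triisopropylsilyl)-1H-indol-3-yl]ethan-1-one | COCC(=O)c1cn([Si](C(C)C)(C(C)C)C(C)C)c2ccccc12 | intermediate
14 | (Z)-2-methoxy-1-[1-(triisopropylsilyl)-1H-indol-3-yl]ethenyl trifluoromethanesulfonate | CO/C=C(\OS(=O)(=O)C(F)(F)F)c1cn([Si](C(C)C)(C(C)C)C(C)C)c2ccccc12 | intermediate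
15 | trimethyl{(Z)-2-methoxy-1-[1-(triisopropylsilyl)-1H-indol-3-yl]ethenyl}stannane | CO/C=C(\[Sn](C)(C)C)c1cn([Si](C(C)C)(C(C)C)C(C)C)c2ccccc12 | intermediate
16 | (E)-{2-methoxy-1-[1-(triisopropylsilyl)-1H-indol-3-yl]ethenyl}lithium (lithium cis to methoxy) | CO/C=C(\[Li])c1cn([Si](C(C)C)(C(C)C)C(C)C)c2ccccc12 | intermediate (not isolated)
17 | racemic tert-butyl 3-{3-hydroxy-2-methoxy-3-[(Z)-2-methoxy-1-(1-triisopropylsilyl-1H-indol-3-yl)ethenyl]-4-oxocyclobut-1-en-1-yl}-2-(2-methylbut-3-en-2-yl)-1H-indole-1-carboxylate | CO/C=C(c1cn([Si](C(C)C)(C(C)C)C(C)C)c2ccccc12)\C1(O)C(=O)C(c2c(C(C)(C)C=C)n(C(=O)OC(C)(C)C)c3ccccc23)=C1OC | intermediate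
18 | tert-butyl 3-[(3Z,5Z)-4-hydroxy-3,6-dimethoxy-1-oxo-5-(1-triisopropylsilyl-1H-indol-3-yl)hexa-1,3,5-trien-2-yl]-2-(2-methylbut-3-en-2-yl)-1H-indole-1-carboxylate (dienylketene) | O=C=C(c1c(C(C)(C)C=C)n(C(=O)OC(C)(C)C)c2ccccc12)/C(OC)=C(O)\C(c1cn([Si](C(C)C)(C(C)C)C(C)C)c2ccccc12)=C/OC | intermediate (not isolated)
19 | racemic tert-butyl 3-{4-hydroxy-3,6-dimethoxy-1-oxo-5-[1-(triisopropylsilyl)-1H-indol-3-yl]cyclohexa-2,4-dien-2-yl}-2-(2-methylbut-3-en-2-yl)-1H-indole-1-carboxylate (cyclohexadienone) | COC1C(=O)C(c2c(C(C)(C)C=C)n(C(=O)OC(C)(C)C)c3ccccc23)=C(OC)C(O)=C1c1cn([Si](C(C)C)(C(C)C)C(C)C)c2ccccc12 | intermediate (not isolated)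
20 | tert-butyl 3-{2,5-dihydroxy-3,6-dimethoxy-4-[1-(triisopropylsilyl)-1H-indol-3-yl]phenyl}-2-(2-methylbut-3-en-2-yl)-1H-indole-1-carboxylate | COc1c(O)c(-c2c(C(C)(C)C=C)n(C(=O)OC(C)(C)C)c3ccccc23)c(OC)c(O)c1-c1cn([Si](C(C)C)(C(C)C)C(C)C)c2ccccc12 | intermediate
21 | tert-butyl 3-{2,5-dimethoxy-3,6-dioxo-4-[1-(triisopropylsilyl)-1H-indol-3-yl]cyclohexa-1,4-dien-1-yl}-2-(2-methylbut-3-en-2-yl)-1H-indole-1-carboxylate | COC1=C(c2cn([Si](C(C)C)(C(C)C)C(C)C)c3ccccc23)C(=O)C(OC)=C(c2c(C(C)(C)C=C)n(C(=O)OC(C)(C)C)c3ccccc23)C1=O | intermediate
22 | tert-butyl 3-[4-(1H-indol-3-yl)-2,5-dimethoxy-3,6-dioxocyclohexa-1,4-dien-1-yl]-2-(2-methylbut-3-en-2-yl)-1H-indole-1-carboxylate | COC1=C(c2c[nH]c3ccccc23)C(=O)C(OC)=C(c2c(C(C)(C)C=C)n(C(=O)OC(C)(C)C)c3ccccc23)C1=O | intermediate (not isolated)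
23 | 2,5-dimethoxy-3-[2-(2-methylbut-3-en-2-yl)-1H-indol-3-yl]-6-(1H-indol-3-yl)cyclohexa-2,5-diene-1,4-dione | C=CC(C)(C)c1[nH]c2ccccc2c1C1=C(OC)C(=O)C(c2c[nH]c3ccccc23)=C(OC)C1=O | target

## Step count and risks

Total: 12 steps. Longest linear sequence: 8 steps (steps 5 to 12, from indole 10). The branch from 1 runs through steps 1, 3 and 4 and joins at step 9; step 2 is a one-step side branch.

**Step 10 (key step).** Three things may go wrong. A minor share of ring opening may occur in the opposite rotational sense, which lets the hydroxyl group capture the ketene as a lactone. The inside methoxy group may slow the 6π closure and give the ketene time for other reactions. The acid-sensitive tertiary, doubly allylic alcohol may ionize before it rearranges. The fallback sets out from 17. The hydroxyl group is silylated (Me3SiCl, imidazole, DMF) to the trimethylsilyl ether F1, which cannot lactonize and no longer ionizes readily. Thermolysis in toluene gives the mono-silylated hydroquinone F2 by the same opening, closure and enolization. Brief treatment with AcOH in aqueous THF cleaves the aryl silyl ether and returns to the route at 20.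

**Step 9.** The vinyllithium may lose lithium methoxide, giving an alkyne, before it adds. Addition may also take place in part at the vinylogous ester carbonyl or at the carbamate. The fallback sets out from triflate 14 and dione 9 and avoids the organolithium. A Nozaki–Hiyama–Kishi coupling (CrCl2, catalytic NiCl2, DMF, rt) generates a far less basic vinylchromium species from 14, which the strained and strongly electrophilic dione should accept. The product is 17, where the route is rejoined; no new compound arises.

**Step 7.** The electron-rich enol triflate may ionize or hydrolyse during isolation, and the geometry may erode if enolization is not under chelate control. The fallback sets out from ketone 13. Condensation with hydrazine gives hydrazone F3 (a mixture of C=N isomers). Barton vinyl iodide synthesis (I2, tetramethylguanidine) gives, after separation of the geometric isomers, the (Z)-vinyl iodide F4 with iodine cis to methoxy. Iodine–lithium exchange with t-BuLi at −78 °C then leads directly to 16, bypassing 14 and 15.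

**Step 3.** Substitution at the hindered C3 may be slow, a second indole may add to the remaining vinylogous acid chloride, and the HCl set free may add to the terminal alkene on long reaction times. The fallback sets out from indole 4. Bromination with NBS gives the 3-bromoindole F5. Deprotonation of N–H with KH, bromine–lithium exchange with t-BuLi and addition to dimethyl squarate give the carbinol F6. Acid (trifluoroacetic anhydride or a trace of HCl) induces loss of methanol with rearrangement to the 3-aryl-4-methoxycyclobutenedione, which is 8, where the route is rejoined.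

**Step 12.** Hydroxide from wet fluoride may attack the methoxy-bearing quinone carbons, or cleavage of the hindered carbamate may be slow enough for the quinone to suffer. The fallback sets out from hydroquinone 20 and removes both N-protecting groups before the oxidation, while the ring is electron-rich and not electrophilic. The same reagents (Bu4NF, then K2CO3 in MeOH, under argon) give the free hydroquinone F7, and Ag2O or air then oxidizes it to 23.

## Further compounds

F1 | step 10 | racemic tert-butyl 3-{2-methoxy-3-[(Z)-2-methoxy-1-(1-triisopropylsilyl-1H-indol-3-yl)ethenyl]-4-oxo-3-(trimethylsilyloxy)cyclobut-1-en-1-yl}-2-(2-methylbut-3-en-2-yl)-1H-indole-1-carboxylate | CO/C=C(c1cn([Si](C(C)C)(C(C)C)C(C)C)c2ccccc12)\C1(O[Si](C)(C)C)C(=O)C(c2c(C(C)(C)C=C)n(C(=O)OC(C)(C)C)c3ccccc23)=C1OC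
F2 | step 10 | tert-butyl 3-{2-hydroxy-3,6-dimethoxy-4-[1-(triisopropylsilyl)-1H-indol-3-yl]-5-(trimethylsilyloxy)phenyl}-2-(2-methylbut-3-en-2-yl)-1H-indole-1-carboxylate | COc1c(O)c(-c2c(C(C)(C)C=C)n(C(=O)OC(C)(C)C)c3ccccc23)c(OC)c(O[Si](C)(C)C)c1-c1cn([Si](C(C)C)(C(C)C)C(C)C)c2ccccc12
F0 | step 9 | none | none
F3 | step 7 | 2-methoxy-1-[1-(triisopropylsilyl)-1H-indol-3-yl]ethan-1-one hydrazone (mixture of C=N isomers) | COCC(=NN)c1cn([Si](C(C)C)(C(C)C)C(C)C)c2ccccc12
F4 | step 7 | (Z)-3-(1-iodo-2-methoxyethenyl)-1-(triisopropylsilyl)-1H-indole | CO/C=C(\I)c1cn([Si](C(C)C)(C(C)C)C(C)C)c2ccccc12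
F5 | step 3 | 3-bromo-2-(2-methylbut-3-en-2-yl)-1H-indole | C=CC(C)(C)c1[nH]c2ccccc2c1Br
F6 | step 3 | racemic 4-hydroxy-2,3-dimethoxy-4-[2-(2-methylbut-3-en-2-yl)-1H-indol-3-yl]cyclobut-2-en-1-one | COC1=C(OC)C(O)(c2c(C(C)(C)C=C)[nH]c3ccccc23)C1=O
F7 | step 12 | 2,5-dimethoxy-3-(1H-indol-3-yl)-6-[2-(2-methylbut-3-en-2-yl)-1H-indol-3-yl]benzene-1,4-diol | COc1c(O)c(-c2c(C(C)(C)C=C)[nH]c3ccccc23)c(OC)c(O)c1-c1c[nH]c2ccccc12
A1 | alternative 1 | 3-(4-iodo-2,3,5,6-tetramethoxyphenyl)-1-(4-methylphenylsulfonyl)-1H-indole | COc1c(OC)c(-c2cn(S(=O)(=O)c3ccc(C)cc3)c3ccccc23)c(OC)c(OC)c1I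
A2 | alternative 1 | N-[2-(3,3-dimethylpent-4-en-1-yn-1-yl)phenyl]-2,2,2-trifluoroacetamide | C=CC(C)(C)C#Cc1ccccc1NC(=O)C(F)(F)F
A3 | alternative 1 | 2-(2-methylbut-3-en-2-yl)-3-[2,3,5,6-tetramethoxy-4-(1-tosylindol-3-yl)phenyl]-1H-indole | COc1c(OC)c(-c2cn(S(=O)(=O)c3ccc(C)cc3)c3ccccc23)c(OC)c(OC)c1-c1c(C(C)(C)C=C)[nH]c2ccccc12
A4 | alternative 2 | tert-butyl 1H-indole-1-carboxylate | CC(C)(C)OC(=O)n1ccc2ccccc21
A5 | alternative 2 | 4,4,5,5-tetramethyl-2-(2-methylbut-3-en-2-yl)-1,3,2-dioxaborolane | C=CC(C)(C)B1OC(C)(C)C(C)(C)O1
A6 | alternative 2 | tert-butyl 2-(2-methylbut-3-en-2-yl)-3-[2,3,5,6-tetramethoxy-4-(1-tosylindol-3-yl)phenyl]indole-1-carboxylate | COc1c(OC)c(-c2cn(S(=O)(=O)c3ccc(C)cc3)c3ccccc23)c(OC)c(OC)c1-c1c(C(C)(C)C=C)n(C(=O)OC(C)(C)C)c2ccccc12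
A7 | alternative 3 | racemic 2,4-dimethoxy-3-[1-(triisopropylsilyl)-1H-indol-3-yl]cyclobut-2-en-1-one | COC1C(=O)C(OC)=C1c1cn([Si](C(C)C)(C(C)C)C(C)C)c2ccccc12
A8 | alternative 3 | 3-(methoxyethynyl)-2-(2-methylbut-3-en-2-yl)-1-{[2-(trimethylsilyl)ethoxy]methyl}-1H-indole | COC#Cc1c(C(C)(C)C=C)n(COCC[Si](C)(C)C)c2ccccc12
A9 | alternative 3 | 3,4,6-trimethoxy-2-[1-{[2-(trimethylsilyl)ethoxy]methyl}-2-(2-methylbut-3-en-2-yl)indol-3-yl]-5-[1-(triisopropylsilyl)indol-3-yl]phenol | COc1c(O)c(-c2c(C(C)(C)C=C)n(COCC[Si](C)(C)C)c3ccccc23)c(OC)c(OC)c1-c1cn([Si](C(C)C)(C(C)C)C(C)C)c2ccccc12
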